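The pitfall was to put the dissolved gas at its saturation value.

    gas phase ⇌ dissolved gas, rate k1*(csat - [dissolved gas]) (k1 = 3.4 /min, csat = 14 mM)
    starting material + dissolved gas ⇌ target (K2 = 680 /M, k2 = 20 /M/min)
    dissolved gas + target → over-reacted product (k3 = 0.83 /M/min)
    2 dissolved gas → homo dimer (k4 = 30 /M/min)
    target ⇌ isomer of the product (K5 = 1.0, k5 = 0.25 /min)

starting material 0.20 M; gas phase 14 mM (held); time 8.0 min

- where a step has two of a species, its rate is k times that concentration squared, and two are used at each turn
- at the start none of the gas is dissolved
- run time (flask): 8.0 min

1. the target standing at 8.0 min, as a percentage of the starting material charged
2. the change that raises the amount of target at 8.0 min, in percent of the starting material charged most ("none" if none brings more than 2 percentage points) (Sunday's / Thursday's / none)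
3. amount of target at 8.0 min, in percent of the starting material charged, after Sunday's

- Sunday's: doubling the saturation concentration of gas phase, all else as stated
- Thursday's: doubling the transfer coefficient of step 1, all else as stated

Sunday's doubled the saturation concentration; Thursday's doubled the transfer coefficient.

I divided the starting material's uptake constant by the transfer coefficient, so time dropped out. This gave the capture number, the uptake constant of the charge over the transfer coefficient, 1.18. Transfer and uptake together relaxed [dissolved gas] within 0.135 min at the charge, far less than 8.0 min, so I balanced the two there and put [dissolved gas] at saturation divided by one plus that number, 6.43 mM. I kept this charge value through the run as an estimate. Dimerisation at 2.48 mM/min was less than the transfer of 25.7 mM/min, so I dropped it.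

Starting material then fell with a pseudo-first-order constant of 0.129 /min. The relaxation half-life of 1.39 min was short against 8.0 min, so target and isomer of the product shared the converted material, with target ahead by 11.7%. That put target at 38.0%.

Sunday's doubled the constant. Thursday's lowered the capture number and gave only 0.176 /min. I chose Sunday's, with target at 49.4%.

The forecast gave 39.3%, Sunday's and 47.5%, holding that Sunday's “raises the dissolved gas and early rate more than doubling the transfer coefficient does”.

The simulation gave 38.9% and 47.6%. Sunday's gained 8.7 percentage points, and Thursday's gained 4 points.

In this flask, [dissolved gas] read 6.36 mM at 0.800 min, against my 6.43 mM from the capture number of 1.18. In the neighbouring flask, charged with 0.80 M of starting material, the capture number was 4.71. The same reckoning put [dissolved gas] there at 2.45 mM, the constant at 0.0491 /min and target at 19.8%. That neighbouring flask gave 22.1% of target, with [dissolved gas] at 3.75 mM and 64% of its starting material unbound at 8.00 min.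

The rate constants come from no measurement; the run is a simulation.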